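Ring C (the quinone) is disconnected across its H–C=C(isopropyl) double bond. Because the isopropyl carbon sits beside the carbonyl that is flanked by the aryloxy carbon, this bond is an aldol-condensation retron: an isobutyl ketone α-carbon condensing with an aldehyde carbon. The key step is a one-pot [3+3] benzannulation: the acyclic aryloxy β-keto ester 9, already carrying rings A and B, adds to but-2-ynal, the enal so formed is closed onto the ketone α-carbon, and loss of the tert-butyl ester aromatizes ring C to phenol 14. The second quinone carbonyl is installed last by para-oxidation of that phenol.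

Key step: step 7

Remarks: Ring A is the terminal aryl ring, ring B the central aryl ring, ring C the quinone ring. "ArO" stands for the 6-isopropyl-2-(2-isopropyl-4-methoxy-5-methylphenoxy)-4-methoxy-3-methylphenoxy group (rings A and B). The target has no stereocentre; 9 and 11 to 13 are racemic and 11 is expected as an E/Z mixture. Compounds 1, 5, 8 and 10 are taken as commercial.

Step 1
Reactants: 1 thymol (2-isopropyl-5-methylphenol)
Product: 2 4-bromo-2-isopropyl-5-methylphenol
Conditions: NBS, MeCN, 0 °C to rt
Reagents that add atoms: N-bromosuccinimide, O=C1CCC(=O)N1Br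
Why: Electrophilic aromatic bromination, in which the hydroxyl group directs to its free para position, the least hindered activated carbon of thymol.

Step 2
Reactants: 2 4-bromo-2-isopropyl-5-methylphenol
Product: 3 2-isopropyl-4-methoxy-5-methylphenol
Conditions: NaOMe, CuI (20 mol%), DMF/MeOH, 110 °C, argon; aq. HCl work-up
Reagents that add atoms: sodium methoxide, C[O-].[Na+]
Why: Copper-catalysed Ullmann-type methoxylation of the aryl bromide, which tolerates the phenol as its sodium salt and places the methoxy group para to the hydroxyl without regiochemical ambiguity.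

Step 3
Reactants: 3 2-isopropyl-4-methoxy-5-methylphenol
Product: 4 2-iodo-6-isopropyl-4-methoxy-3-methylphenol
Conditions: NIS, TsOH·H2O (10 mol%), MeCN, 0 °C
Reagents that add atoms: N-iodosuccinimide, O=C1CCC(=O)N1I
Why: Electrophilic aromatic iodination at the only free position ortho to the hydroxyl group, which is more activated and less hindered than the ring CH between the isopropyl and methoxy groups; the iodide is chosen because it should couple more readily than a bromide in step 5.

Step 4
Reactants: 4 2-iodo-6-isopropyl-4-methoxy-3-methylphenol; 5 tert-butyl bromoacetate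
Product: 6 tert-butyl 2-(2-iodo-6-isopropyl-4-methoxy-3-methylphenoxy)acetate
Conditions: K2CO3, DMF, rt
Reagents that add atoms: none
Why: Williamson ether synthesis (SN2 of the phenoxide on a primary α-bromo ester), which masks the hindered phenol through the copper coupling and installs the O–CH2 unit whose carbon becomes the aryloxy-bearing carbon of ring C.

Step 5
Reactants: 6 tert-butyl 2-(2-iodo-6-isopropyl-4-methoxy-3-methylphenoxy)acetate; 3 2-isopropyl-4-methoxy-5-methylphenol
Product: 7 tert-butyl 2-(ArO)acetate
Conditions: CuI (10 mol%), picolinic acid (20 mol%), K3PO4, DMSO, 90 °C, argon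
Reagents that add atoms: none
Why: Ullmann diaryl ether synthesis (copper-catalysed C–O coupling of an aryl iodide with a phenoxide), using a picolinate-ligated copper catalyst that accepts ortho substituents on both partners, while the tert-butyl ester is inert to phosphate base and phenoxide.

Step 6
Reactants: 7 tert-butyl 2-(ArO)acetate; 8 3-methylbutanoyl chloride
Product: 9 tert-butyl 2-(ArO)-5-methyl-3-oxohexanoate (racemic)
Conditions: LiN(SiMe3)2 (2.1 equiv), THF, −78 °C; then 8, −78 to −40 °C; aq. NH4Cl
Reagents that add atoms: none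
Why: Crossed Claisen condensation, in which the deprotonated α-aryloxy ester is C-acylated by the acid chloride and the second equivalent of base takes up the acidic proton of the β-keto ester as it forms; the new stereocentre is racemic and is lost in step 7.

Step 7
Reactants: 9 tert-butyl 2-(ArO)-5-methyl-3-oxohexanoate; 10 but-2-ynal
Product: 14 6-isopropyl-3-methyl-2-(ArO)phenol, via enal adduct 11 (not isolated), via dienone ester 12 (not isolated), via dienone acid 13 (not isolated)
Conditions: 10 (1.2 equiv), Cs2CO3 (20 mol%), MeCN, 0 °C to rt; then pyrrolidine (20 mol%), AcOH (20 mol%), 50 °C; then solvent switch to PhMe, TsOH·H2O (1 equiv), 80 °C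
Reagents that add atoms: none
Why: Catalytic Cs2CO3 makes the β-dicarbonyl carbon of 9 add in a Michael reaction to the methyl-bearing alkyne carbon of 10, giving enal 11 in which the aryloxy carbon is quaternary and the isobutyl CH2 is the only enolizable ketone position. Pyrrolidinium acetate then turns the enal into an iminium ion, equilibrates its E and Z forms through the dienamine, and lets the enol of the ketone attack the iminium carbon; loss of the amine gives dienone 12, so ring C is closed by a 6-(enolendo)-exo-trig intramolecular aldol (Mannich-type) condensation that creates the HC=C(isopropyl) bond. TsOH finally cleaves the tert-butyl ester to the β-keto acid 13, which loses CO2 and lands directly on the aromatic phenol 14. The closest known reaction type is the Michael/aldol [3+3] benzannulation of β-keto esters and other 1,3-dinucleophilic ketones with alkynals and alkynones. The quaternary stereocentre of 11 to 13 is racemic and disappears on aromatization, so no stereocontrol is needed. The step needs the aryloxy carbon to bond to the methyl-bearing carbon and the isobutyl carbon to the aldehyde carbon; the substrate secures this because its β-dicarbonyl carbon is the only soft carbon nucleophile for the conjugate addition (aldol addition at the aldehyde is reversible) and, once that carbon is quaternary, only the isobutyl CH2 can condense with the aldehyde.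

Step 8
Reactants: 14 6-isopropyl-3-methyl-2-(ArO)phenol
Product: 15 6-isopropyl-3-methyl-2-(ArO)cyclohexa-2,5-diene-1,4-dione (CNP0335608.0)
Conditions: (KSO3)2NO (Fremy's salt, 2.5 equiv), KH2PO4, acetone/H2O, 0 °C to rt
Reagents that add atoms: potassium nitrosodisulfonate (Fremy's salt), [K+].[K+].[O]N(S(=O)(=O)[O-])S(=O)(=O)[O-]
Why: Teuber oxidation, in which one nitrosodisulfonate radical abstracts the phenolic hydrogen and a second couples at the free para carbon before imidodisulfonate is lost to give the para-quinone; both ortho positions are substituted and rings A and B carry no free hydroxyl, so only ring C should be oxidized.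

Compound list
1 | thymol (2-isopropyl-5-methylphenol) | Cc1ccc(C(C)C)c(O)c1 | starting material
2 | 4-bromo-2-isopropyl-5-methylphenol | Cc1cc(O)c(C(C)C)cc1Br | intermediate
3 | 2-isopropyl-4-methoxy-5-methylphenol | COc1cc(C(C)C)c(O)cc1C | intermediate
4 | 2-iodo-6-isopropyl-4-methoxy-3-methylphenol | COc1cc(C(C)C)c(O)c(I)c1C | intermediate
5 | tert-butyl bromoacetate | BrCC(=O)OC(C)(C)C | starting material
6 | tert-butyl 2-(2-iodo-6-isopropyl-4-methoxy-3-methylphenoxy)acetate | COc1cc(C(C)C)c(OCC(=O)OC(C)(C)C)c(I)c1C | intermediate
7 | tert-butyl 2-[6-isopropyl-2-(2-isopropyl-4-methoxy-5-methylphenoxy)-4-methoxy-3-methylphenoxy]acetate | COc1cc(C(C)C)c(Oc2c(C)c(OC)cc(C(C)C)c2OCC(=O)OC(C)(C)C)cc1C | intermediate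
8 | 3-methylbutanoyl chloride | CC(C)CC(=O)Cl | starting material
9 | tert-butyl 2-(ArO)-5-methyl-3-oxohexanoate, racemic | COc1cc(C(C)C)c(Oc2c(C)c(OC)cc(C(C)C)c2OC(C(=O)OC(C)(C)C)C(=O)CC(C)C)cc1C | intermediate
10 | but-2-ynal | CC#CC=O | starting material
11 | tert-butyl 2-(ArO)-3-methyl-2-(3-methylbutanoyl)-5-oxopent-3-enoate, racemic, E/Z mixture, not isolated | COc1cc(C(C)C)c(Oc2c(C)c(OC)cc(C(C)C)c2OC(C(=O)OC(C)(C)C)(C(=O)CC(C)C)C(C)=CC=O)cc1C | intermediate
12 | tert-butyl 1-(ArO)-3-isopropyl-6-methyl-2-oxocyclohexa-3,5-diene-1-carboxylate, racemic, not isolated | COc1cc(C(C)C)c(Oc2c(C)c(OC)cc(C(C)C)c2OC2(C(=O)OC(C)(C)C)C(C)=CC=C(C(C)C)C2=O)cc1C | intermediate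
13 | 1-(ArO)-3-isopropyl-6-methyl-2-oxocyclohexa-3,5-diene-1-carboxylic acid, racemic, not isolated | COc1cc(C(C)C)c(Oc2c(C)c(OC)cc(C(C)C)c2OC2(C(=O)O)C(C)=CC=C(C(C)C)C2=O)cc1C | intermediate
14 | 6-isopropyl-3-methyl-2-[6-isopropyl-2-(2-isopropyl-4-methoxy-5-methylphenoxy)-4-methoxy-3-methylphenoxy]phenol | COc1cc(C(C)C)c(Oc2c(C)c(OC)cc(C(C)C)c2Oc2c(C)ccc(C(C)C)c2O)cc1C | intermediate
15 | 6-isopropyl-3-methyl-2-[6-isopropyl-2-(2-isopropyl-4-methoxy-5-methylphenoxy)-4-methoxy-3-methylphenoxy]cyclohexa-2,5-diene-1,4-dione (CNP0335608.0) | COc1cc(C(C)C)c(Oc2c(C)c(OC)cc(C(C)C)c2OC2=C(C)C(=O)C=C(C(C)C)C2=O)cc1C | target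

Total step count: 8. Longest linear sequence: 8 steps (1 → 2 → 3 → 4 → 6 → 7 → 9 → 14 → 15).

Steps most likely to fail

Step 7. The conjugate addition may lose to base-induced oligomerization of the ynal or to attack through the enolate oxygen. The enal may fail to equilibrate to the Z form, so the ring cannot close. The 2,4-cyclohexadienone may dimerize by Diels–Alder reaction before the ester is removed. The fallback sets out from 9 and comes back at 14, using an enal instead of the ynal and aromatizing ring C in a separate oxidation. Michael addition of 9 to (E)-but-2-enal (K2CO3, MeCN) should give the saturated keto aldehyde tert-butyl 2-(ArO)-3-methyl-2-(3-methylbutanoyl)-5-oxopentanoate F1, which has no double-bond geometry to control. Pyrrolidinium acetate then closes ring C by the same aldol condensation to tert-butyl 1-(ArO)-3-isopropyl-6-methyl-2-oxocyclohex-3-ene-1-carboxylate F2. TsOH·H2O in toluene at 80 °C removes the ester group to give 6-(ArO)-2-isopropyl-5-methylcyclohex-2-en-1-one F3. Aerobic dehydrogenation (Pd(O2CCF3)2, 2-(dimethylamino)pyridine, TsOH, O2, DMSO, 80 °C) aromatizes F3 to 14.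

Step 5. Oxidative addition and C–O bond formation at an iodine flanked by two ortho substituents may be too slow, so that protodeiodination and oxidative degradation of the electron-rich phenol take over. The fallback sets out from 4 and comes back at 7, replacing the copper coupling by addition–elimination on a quinone. Oxidative demethylation of 4 with (NH4)2Ce(NO3)6 (MeCN/H2O, 0 °C) should give 2-iodo-6-isopropyl-3-methyl-1,4-benzoquinone F4. Phenol 3 with Cs2CO3 in DMF displaces the iodide to give 2-(2-isopropyl-4-methoxy-5-methylphenoxy)-6-isopropyl-3-methyl-1,4-benzoquinone F5. Na2S2O4 (EtOAc/H2O) reduces it to 2-(2-isopropyl-4-methoxy-5-methylphenoxy)-6-isopropyl-3-methylbenzene-1,4-diol F6. One equivalent of MeI with K2CO3 in acetone methylates the less hindered hydroxyl (beside the methyl group) to give 6-isopropyl-2-(2-isopropyl-4-methoxy-5-methylphenoxy)-4-methoxy-3-methylphenol F7. Alkylation of F7 with 5 (K2CO3, DMF) gives 7.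

Step 6. O-acylation of the enolate, proton transfer from the product to unreacted enolate, or ketene formation from the acid chloride may stop the C-acylation at low conversion. The fallback sets out from 7 and comes back at 9, replacing the acylation by an aldol addition and an oxidation. Deprotonation of 7 with LiN(iPr)2 (THF, −78 °C) and addition of 3-methylbutanal should give tert-butyl 2-(ArO)-3-hydroxy-5-methylhexanoate F8 as a diastereomer mixture. Dess–Martin periodinane (CH2Cl2, NaHCO3) then oxidizes F8 to 9.

Further compounds
F1 | step 7 | tert-butyl 2-(ArO)-3-methyl-2-(3-methylbutanoyl)-5-oxopentanoate (diastereomer mixture) | COc1cc(C(C)C)c(Oc2c(C)c(OC)cc(C(C)C)c2OC(C(=O)OC(C)(C)C)(C(=O)CC(C)C)C(C)CC=O)cc1C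
F2 | step 7 | tert-butyl 1-(ArO)-3-isopropyl-6-methyl-2-oxocyclohex-3-ene-1-carboxylate (diastereomer mixture) | COc1cc(C(C)C)c(Oc2c(C)c(OC)cc(C(C)C)c2OC2(C(=O)OC(C)(C)C)C(C)CC=C(C(C)C)C2=O)cc1C
F3 | step 7 | 6-(ArO)-2-isopropyl-5-methylcyclohex-2-en-1-one (diastereomer mixture) | COc1cc(C(C)C)c(Oc2c(C)c(OC)cc(C(C)C)c2OC2C(C)CC=C(C(C)C)C2=O)cc1C
F4 | step 5 | 2-iodo-6-isopropyl-3-methyl-1,4-benzoquinone | CC1=C(I)C(=O)C(C(C)C)=CC1=O
F5 | step 5 | 2-(2-isopropyl-4-methoxy-5-methylphenoxy)-6-isopropyl-3-methyl-1,4-benzoquinone | CC1=C(Oc2cc(C)c(OC)cc2C(C)C)C(=O)C(C(C)C)=CC1=O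
F6 | step 5 | 2-(2-isopropyl-4-methoxy-5-methylphenoxy)-6-isopropyl-3-methylbenzene-1,4-diol | Cc1c(O)cc(C(C)C)c(O)c1Oc1cc(C)c(OC)cc1C(C)C
F7 | step 5 | 6-isopropyl-2-(2-isopropyl-4-methoxy-5-methylphenoxy)-4-methoxy-3-methylphenol | Cc1c(OC)cc(C(C)C)c(O)c1Oc1cc(C)c(OC)cc1C(C)C
F8 | step 6 | tert-butyl 2-(ArO)-3-hydroxy-5-methylhexanoate (diastereomer mixture) | COc1cc(C(C)C)c(Oc2c(C)c(OC)cc(C(C)C)c2OC(C(=O)OC(C)(C)C)C(O)CC(C)C)cc1C
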